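**Plan**
- The benzenoid ring is cut at C4a–C5 and C8–C8a. Ring carbons C5–C8, oxygenated at C5 and C7, correspond to a 1-methoxy-1,3-bis(silyloxy)butadiene; the fusion bond C4a=C8a is the C5=C6 bond of a monocyclic 4-pyranone that carries a sulfinyl group on the future C4a.
- The pyranone is cut at O1–C6 and at the acyl bond next to C2, giving hexacosanoyl chloride and an α-sulfinyl enaminone built from methyl p-tolyl sulfoxide, ethyl acetate and DMF dimethyl acetal.
- Forward: sulfinylacetone, then enaminone, then C-acylation to attach the C25 chain, then acid closure of the pyranone ring. The diene is made in two steps from methyl acetoacetate. The benzene ring is formed last by cycloaddition and aromatising elimination, and acidic work-up frees the 5,7-diol.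
- Stereochemistry: the target has none. The cycloadduct's transient stereocentres and the sulfur stereocentre are erased by the eliminations.

Key step: step 7

Remark: the target has no stereocentre and no stereogenic double bond, so it is a single achiral compound and no enantiocontrol is needed; the sulfoxide is used as the racemate.

Step 1
Reactants: 1 methyl p-tolyl sulfoxide (racemic)
Product: 2 1-(p-tolylsulfinyl)propan-2-one
Conditions: LDA (2.0 equiv), 1 (2.0 equiv), THF, −78 °C; EtOAc (1.0 equiv), −78 → 0 °C; 1 M HCl to pH 3; surplus 1 recovered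
Reagents that add atoms: ethyl acetate, CCOC(C)=O
Why: Claisen-type acylation of the α-sulfinyl carbanion is the standard β-keto sulfoxide synthesis, and the second equivalent of carbanion deprotonates the more acidic product so that over-addition should not occur.

Step 2
Reactants: 2 1-(p-tolylsulfinyl)propan-2-one
Product: 3 4-(dimethylamino)-3-(p-tolylsulfinyl)but-3-en-2-one
Conditions: Me2NCH(OMe)2 (1.1 equiv), toluene, rt → 50 °C
Reagents that add atoms: N,N-dimethylformamide dimethyl acetal, COC(OC)N(C)C
Why: Enaminone formation by condensation of an amide acetal with an active methylene should occur at the CH2 flanked by C=O and S=O, far faster than at the methyl group, which puts the future pyranone C6 on the sulfur-bearing carbon.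

Step 3
Reactants: 4 hexacosanoic acid
Product: 5 hexacosanoyl chloride
Conditions: (COCl)2 (1.5 equiv), DMF (cat.), CH2Cl2, rt → 40 °C; evaporate, use crude
Reagents that add atoms: oxalyl chloride, O=C(Cl)C(=O)Cl
Why: Vilsmeier-catalysed conversion of a carboxylic acid into its chloride is routine and the saturated chain is inert.

Step 4
Reactants: 3 4-(dimethylamino)-3-(p-tolylsulfinyl)but-3-en-2-one; 5 hexacosanoyl chloride
Product: 7 2-pentacosyl-5-(p-tolylsulfinyl)-4H-pyran-4-one, via diketo enaminone 6 (not isolated)
Conditions: 3 (1.1 equiv), LiHMDS (2.3 equiv), THF, −78 °C; 5 in THF, −78 → −20 °C; aq. HCl quench; crude 6, TFA, CH2Cl2, rt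
Reagents that add atoms: none
Why: This is the established enaminone route to 2-substituted 4-pyranones, in which Claisen-type C-acylation of the kinetic methyl ketone enolate (preformed at −78 °C so that it outcompetes O-acylation of the sulfoxide) gives diketone 6 and acid then drives addition–elimination of the enol oxygen onto the aminomethylene carbon with loss of dimethylamine.

Step 5
Reactants: 8 methyl acetoacetate
Product: 9 methyl 3-(trimethylsilyloxy)but-2-enoate
Conditions: TMSCl (1.2 equiv), Et3N (1.3 equiv), hexane, rt; filter, distil
Reagents that add atoms: chlorotrimethylsilane, C[Si](C)(C)Cl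
Why: Soft enolisation and O-silylation of a β-keto ester is the standard silyl enol ether formation.

Step 6
Reactants: 9 methyl 3-(trimethylsilyloxy)but-2-enoate
Product: 10 1-methoxy-1,3-bis(trimethylsilyloxy)buta-1,3-diene
Conditions: LDA (1.1 equiv), THF, −78 °C; TMSCl (1.2 equiv), −78 °C → rt; evaporate, hexane, filter under argon; use at once
Reagents that add atoms: chlorotrimethylsilane, C[Si](C)(C)Cl
Why: γ-Deprotonation of the silyloxy crotonate to the lithium dienolate followed by O-silylation is the usual preparation of 1,3-bis(silyloxy) dienes from acetoacetates.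

Step 7
Reactants: 7 2-pentacosyl-5-(p-tolylsulfinyl)-4H-pyran-4-one; 10 1-methoxy-1,3-bis(trimethylsilyloxy)buta-1,3-diene
Product: 13 5,7-dihydroxy-2-pentacosyl-4H-chromen-4-one, via sulfinyl cycloadduct 11 (not isolated), via silyl ether 12 (not isolated)
Conditions: 10 (3 equiv), toluene, rt → 80 °C; then 1 M HCl, THF, rt
Reagents that add atoms: none
Why: Proposed new method: the electron-rich diene 10 should add to the C5=C6 bond of pyranone 7 (the future C4a=C8a) in a normal-demand Diels–Alder reaction, or in its polar limit by Mukaiyama–Michael attack of the diene CH2 on C6 followed by ring closure of the α-sulfinyl enolate onto the silyloxycarbenium carbon, to give the cis-fused adduct 11 with the sulfinyl group and H-8a syn. On warming, syn-elimination of p-toluenesulfenic acid should restore C4a=C8a, the mixed methyl silyl ketal at C5 should collapse with loss of methoxytrimethylsilane, the resulting dienone should tautomerise to phenol 12, and aqueous acid removes the remaining silyl group. The closest known reaction types are the benzannulations of halo- and sulfinylquinones with 1,1,3-trioxygenated butadienes and the Diels–Alder reactions of chromones and 4-pyranones bearing an acceptor at C3; a 3-sulfinyl 4-pyranone has not been shown to react this way. The new six-membered carbocycle closes by suprafacial [4+2] addition (6-exo-trig in the stepwise limit), and the stereocentres that arise at C4a, C5 and C8a, like the one at sulfur, need no control because all are erased on aromatisation. The step needs regioselectivity (CH2 terminus to C8a, ketene-acetal carbon to C4a) and site selectivity (C5=C6, not C2=C3 of the pyranone): C6 is the unsubstituted β-carbon of both the enone and the vinyl sulfoxide and should take the nucleophilic diene terminus, whereas C2=C3 is activated by the carbonyl alone and is deactivated and shielded by the pentacosyl chain.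

**Compound list**
1 | methyl p-tolyl sulfoxide (racemic) | Cc1ccc(S(C)=O)cc1 | starting material
2 | 1-(p-tolylsulfinyl)propan-2-one (racemic at sulfur) | CC(=O)CS(=O)c1ccc(C)cc1 | intermediate
3 | 4-(dimethylamino)-3-(p-tolylsulfinyl)but-3-en-2-one (C=C geometry not defined, without consequence) | CC(=O)C(=CN(C)C)S(=O)c1ccc(C)cc1 | intermediate
4 | hexacosanoic acid | CCCCCCCCCCCCCCCCCCCCCCCCCC(=O)O | starting material
5 | hexacosanoyl chloride | CCCCCCCCCCCCCCCCCCCCCCCCCC(=O)Cl | intermediate
6 | 1-(dimethylamino)-2-(p-tolylsulfinyl)triacont-1-ene-3,5-dione (not isolated; C=C geometry not defined) | CCCCCCCCCCCCCCCCCCCCCCCCCC(=O)CC(=O)C(=CN(C)C)S(=O)c1ccc(C)cc1 | intermediate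
7 | 2-pentacosyl-5-(p-tolylsulfinyl)-4H-pyran-4-one (racemic at sulfur) | CCCCCCCCCCCCCCCCCCCCCCCCCc1cc(=O)c(S(=O)c2ccc(C)cc2)co1 | intermediate
8 | methyl acetoacetate | CC(=O)CC(=O)OC | starting material
9 | methyl 3-(trimethylsilyloxy)but-2-enoate (C=C geometry not defined, without consequence) | COC(=O)C=C(C)O[Si](C)(C)C | intermediate
10 | 1-methoxy-1,3-bis(trimethylsilyloxy)buta-1,3-diene (C1=C2 geometry not defined, without consequence) | COC(O[Si](C)(C)C)=CC(=C)O[Si](C)(C)C | intermediate
11 | 5-methoxy-2-pentacosyl-4a-(p-tolylsulfinyl)-5,7-bis(trimethylsilyloxy)-4a,5,8,8a-tetrahydro-4H-chromen-4-one (not isolated; cis-fused, mixture of diastereomers) | CCCCCCCCCCCCCCCCCCCCCCCCCC1=CC(=O)C2(S(=O)c3ccc(C)cc3)C(OC)(O[Si](C)(C)C)C=C(O[Si](C)(C)C)CC2O1 | intermediate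
12 | 5-hydroxy-2-pentacosyl-7-(trimethylsilyloxy)-4H-chromen-4-one (not isolated) | CCCCCCCCCCCCCCCCCCCCCCCCCc1cc(=O)c2c(O)cc(O[Si](C)(C)C)cc2o1 | intermediate
13 | 5,7-dihydroxy-2-pentacosyl-4H-chromen-4-one | CCCCCCCCCCCCCCCCCCCCCCCCCc1cc(=O)c2c(O)cc(O)cc2o1 | target

**Step count**
Total steps: 7. Longest linear sequence: 4 steps (steps 1, 2, 4, 7).

**Steps most likely to fail**

Step 7. The diene may be lost by hydrolysis or silyl migration faster than it adds to the only moderately activated pyranone. Alternatively, conjugate addition at C6 may be followed by β-elimination of the ring oxygen, which opens the pyranone instead of closing the carbocycle. The fallback uses known chemistry, sets out from 5 and returns at 13. Commercial 2,4,6-trihydroxyacetophenone is converted with LiHMDS (4 equiv, THF, −78 °C) into its lithium polyanion and C-acylated with 5 to give 1-(2,4,6-trihydroxyphenyl)octacosane-1,3-dione F1. Heating this β-diketone in acetic acid with catalytic H2SO4 should cyclodehydrate it to 13, as in the standard preparation of 5,7-dihydroxyflavones and 2-alkylchromones.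

Step 4. The acid chloride may acylate the sulfinyl oxygen (Pummerer-type consumption of the sulfoxide) or the enolate oxygen, and the poor low-temperature solubility of the C26 chain makes this worse. The sulfoxide may also degrade during the acidic ring closure. The fallback carries sulfur at the sulfide level, sets out from 5 and returns at 7. 4-Methylbenzenethiol is alkylated with chloroacetone (K2CO3, acetone) to give 1-(p-tolylthio)propan-2-one F2. DMF dimethyl acetal converts it into 4-(dimethylamino)-3-(p-tolylthio)but-3-en-2-one F3. LiHMDS and then 5 give 1-(dimethylamino)-2-(p-tolylthio)triacont-1-ene-3,5-dione F4, which TFA closes to 2-pentacosyl-5-(p-tolylthio)-4H-pyran-4-one F5. One equivalent of mCPBA (CH2Cl2, −20 °C) should then oxidise sulfur chemoselectively to give 7.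

Step 6. The bis-silyl diene may suffer protodesilylation or C-silylation during trapping and isolation, and may not survive storage or the temperature of step 7. The fallback uses a more robust methyl-capped diene with a late demethylation, sets out from 8 and returns at 13. Trimethyl orthoformate with catalytic H2SO4 converts 8 into methyl (E)-3-methoxybut-2-enoate F6. LDA and TMSCl give the distillable 1,3-dimethoxy-1-(trimethylsilyloxy)buta-1,3-diene F7. Reaction with 7 under the conditions of step 7 should give 5,7-dimethoxy-2-pentacosyl-4a-(p-tolylsulfinyl)-5-(trimethylsilyloxy)-4a,5,8,8a-tetrahydro-4H-chromen-4-one F8, which aromatises in the flask to 5-hydroxy-7-methoxy-2-pentacosyl-4H-chromen-4-one F9. BBr3 in CH2Cl2 cleaves the aryl methyl ether to give 13.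

Further compounds
F1 | step 7 | 1-(2,4,6-trihydroxyphenyl)octacosane-1,3-dione | CCCCCCCCCCCCCCCCCCCCCCCCCC(=O)CC(=O)c1c(O)cc(O)cc1O
F2 | step 4 | 1-(p-tolylthio)propan-2-one | CC(=O)CSc1ccc(C)cc1
F3 | step 4 | 4-(dimethylamino)-3-(p-tolylthio)but-3-en-2-one | CC(=O)C(=CN(C)C)Sc1ccc(C)cc1
F4 | step 4 | 1-(dimethylamino)-2-(p-tolylthio)triacont-1-ene-3,5-dione | CCCCCCCCCCCCCCCCCCCCCCCCCC(=O)CC(=O)C(=CN(C)C)Sc1ccc(C)cc1
F5 | step 4 | 2-pentacosyl-5-(p-tolylthio)-4H-pyran-4-one | CCCCCCCCCCCCCCCCCCCCCCCCCc1cc(=O)c(Sc2ccc(C)cc2)co1
F6 | step 6 | methyl (E)-3-methoxybut-2-enoate | C/C(OC)=C\C(=O)OC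
F7 | step 6 | 1,3-dimethoxy-1-(trimethylsilyloxy)buta-1,3-diene | COC(=C)C=C(OC)O[Si](C)(C)C
F8 | step 6 | 5,7-dimethoxy-2-pentacosyl-4a-(p-tolylsulfinyl)-5-(trimethylsilyloxy)-4a,5,8,8a-tetrahydro-4H-chromen-4-one | CCCCCCCCCCCCCCCCCCCCCCCCCC1=CC(=O)C2(S(=O)c3ccc(C)cc3)C(OC)(O[Si](C)(C)C)C=C(OC)CC2O1
F9 | step 6 | 5-hydroxy-7-methoxy-2-pentacosyl-4H-chromen-4-one | CCCCCCCCCCCCCCCCCCCCCCCCCc1cc(=O)c2c(O)cc(OC)cc2o1
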